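The earlier runs and the new flask were generated by integration with made-up constants; noise was put on by code.

**One step.** In a one-step world, first order in substrate, the logarithm of the share of substrate left falls at a single constant from the first reading to the last. I test that on the spring run; the summer flask repeats the spring charge, 250 mM of substrate and 25.0 mM of free catalyst.

| setting | spring | noon | dusk | dawn | summer |
|---|---|---|---|---|---|
| substrate | 250 mM | 100 mM | 250 mM | 380 mM | 250 mM |
| free catalyst | 25.0 mM | 25.0 mM | 13.0 mM | 25.0 mM | 25.0 mM |
| time |  |  |  |  | 300 min |

| run | time / min | [target] / mM |
|---|---|---|
| spring run | 17 | 29.6 |
| spring run | 34 | 51.6 |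
| spring run | 51 | 69.0 |
| spring run | 69 | 81.1 |
| spring run | 86 | 89.9 |
| spring run | 100 | 97.1 |
| spring run | 120 | 106.5 |
| noon run | 17 | 11.9 |
| noon run | 34 | 23.4 |
| noon run | 51 | 32.5 |
| noon run | 69 | 37.5 |
| noon run | 86 | 42.3 |
| noon run | 100 | 46.3 |
| noon run | 120 | 49.9 |
| dusk run | 17 | 16.7 |
| dusk run | 34 | 31.1 |
| dusk run | 51 | 43.8 |
| dusk run | 69 | 57.0 |
| dusk run | 86 | 66.9 |
| dusk run | 100 | 74.5 |
| dusk run | 120 | 84.4 |
| dawn run | 17 | 40.0 |
| dawn run | 34 | 72.8 |
| dawn run | 51 | 95.3 |
| dawn run | 69 | 111.1 |
| dawn run | 86 | 124.4 |
| dawn run | 100 | 135.2 |
| dawn run | 120 | 147.8 |

(standard deviation of a reading: 0.8 mM)

- order of the initial rate in [free catalyst], near the charge of the spring run, the rate being that where two percent of its substrate are target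
- order of the initial rate in [substrate], near the charge of the spring run, the rate being that where two percent of its substrate are target (one fixed amount of target, the same in the runs compared)
- the noon run starts with 150 mM less of substrate than the spring run, and with no target. Compared where both hold the same amount of substrate, once fifteen percent of what the noon run was charged with has turned into target, is the noon run faster, slower or alike (within a tenth)?
- target in the summer run at 300 min, as a share of the substrate charged

- Overall: substrate -> target, with free catalyst as catalyst.
- Constant volume, constant temperature.
- The analysis sees a species whether free or bound.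
- An order is taken over about fifteen percent of the charge, up and down.

**Two constants.** The spring run breaks that picture. Over its first 17 min the share left falls at 0.00741 min⁻¹. Late I read the tail constant, the share of the remaining substrate that turns per minute between the readings at 86 min and 120 min (a pseudo-first-order constant): 0.00322 min⁻¹, slower than at the start. So I keep the 42.6% of the charge turned at 120 min as the large part and reckon just what the tail adds.

**What matters.** I take each input in turn. The scatter on the last reading is 0.320% of the charge, which moves the outcome by 0.18 percentage points. The dusk run, with 13.0 mM of free catalyst, reads a tail constant of 0.00295 min⁻¹; put in place of the spring value, it moves the outcome by 1.6 points, more than the reading's scatter does. So the tail constant has to be known well, and the last reading less so.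

**My number.** Held for 180 min, the spring tail constant brings target to 67.8% of the charge. Between 51 min and 86 min the same constant reads 0.00351 min⁻¹, higher than the late value, so I treat my number as the high side.

**The forecast.** It gives order 1 in free catalyst, order 0.85 in substrate, the noon run faster, and 62% at 300 min: “Extrapolating with a flat-to-slowly-falling constant gives about 58–66% at 300 min.” Its value stands below mine.

**The flask.** The simulation gives order 1.3 in free catalyst, above the forecast, order 0.88 in substrate, the noon run faster by a ratio of 2.8, and 65.0%.

    free catalyst + substrate ⇌ catalyst-substrate complex, settled at all times (0.5100 M⁻¹)
    catalyst-substrate complex + free catalyst → target + 2 free catalyst (19.20 M⁻¹ min⁻¹)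
    free catalyst + target → spent catalyst + target (0.3276 M⁻¹ min⁻¹)
    substrate → target (0.002814 min⁻¹)

**What ran.** Early in the spring run, free catalyst binds substrate and the catalyst-substrate complex meets a second free catalyst, with a total rate of 1.9 mM min⁻¹ where two percent of the substrate have turned, against 0.704 mM min⁻¹ for the plain step on the full charge, while target turns free catalyst into spent catalyst. The plain step runs from the start to 300 min in the summer run, and the spring tail constant held that long lands 2.8 points above the summer share. On the dusk run, its own tail constant from 120 min puts target at half the charge at 215 min, and the run stands there at 221 min.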